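**Plan**

- Retrosynthetic cuts, in order: C2–C1' (aryl added to a chromone), O1–C2 and C2–C3 of ring C (enaminone closure), C4–C4a (acetyl group, by formylation), then ring A at C8–C8a, C6–C7 and C4a–C8a.
- Enabling feature: ring A is hexasubstituted, with three oxygens (C5, C7, C8a) that must be told apart and carbons at C6 (methyl), C8 (prenyl) and C4a. A cyclobutenone–siloxyalkyne benzannulation takes C7/C8 from the alkyne, C4a/C5/C6 from the cyclobutenone and C8a from its carbonyl, and leaves only O8a unprotected.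
- Forward: ring A first, then the acetyl group at C4a, ring C as a chromone closed on the free O8a, ring B by conjugate arylation, then deprotection.
- Stereochemistry: the single centre C2 (S) is set by the chiral pyridine–oxazoline ligand in the palladium-catalysed arylation; the later steps are acidic or buffered, so ring C should not open.

Key step: step 5

Assumption: the (R)-configured ligand is taken to give the 2S flavanone, by analogy with the sense of induction of the (S)-ligand on cyclic enones (same face, 2R on a chromone); if the sense proves opposite, the (S)-ligand is used. The cyclobutane-1,3-dione is drawn as its enol.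

Abbreviations: MOM = methoxymethyl, TIPS = triisopropylsilyl, prenyl = 3-methylbut-2-en-1-yl.

**Route**

Step 1
Reactants: 1 1-ethoxyprop-1-yne; 2 acetyl chloride
Product: 4 3-ethoxy-2-methylcyclobut-2-en-1-one, via ketene 3 (not isolated)
Conditions: Et3N, Et2O, 0 °C → rt, slow addition of 2
Reagents that add atoms: none
Why: Triethylamine dehydrochlorinates acetyl chloride to ketene, which is trapped in a regioselective ketene–ynol ether [2+2] cycloaddition (carbonyl carbon to the methyl-bearing alkyne carbon), the standard route to 3-alkoxycyclobutenones.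

Step 2
Reactants: 4 3-ethoxy-2-methylcyclobut-2-en-1-one
Product: 5 3-hydroxy-2-methylcyclobut-2-en-1-one (enol of 2-methylcyclobutane-1,3-dione)
Conditions: 1 M HCl aq, THF, 0 °C → rt
Reagents that add atoms: water, O
Why: Acid-catalysed hydrolysis of the vinylogous ester (addition–elimination at C3) frees the vinylogous acid, the classical way from 3-ethoxycyclobutenones to cyclobutane-1,3-diones.

Step 3
Reactants: 5 3-hydroxy-2-methylcyclobut-2-en-1-one
Product: 6 3-(methoxymethoxy)-2-methylcyclobut-2-en-1-one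
Conditions: MOMCl, i-Pr2NEt, CH2Cl2, 0 °C
Reagents that add atoms: chloromethyl methyl ether, COCCl
Why: Williamson-type O-alkylation of the acidic, symmetrical dione enol with a hard electrophile should give a single vinylogous ester whose acetal can be removed under mild acid at the end.

Step 4
Reactants: 7 ethyl 4-methylpent-3-enoate
Product: 10 triisopropyl[(5-methylhex-4-en-1-yn-1-yl)oxy]silane, via dibromoenolate 8 (not isolated), via lithium ynolate 9 (not isolated)
Conditions: CH2Br2, lithium 2,2,6,6-tetramethylpiperidide, THF, −78 °C; add 7; LiN(SiMe3)2; n-BuLi, −78 → 20 °C; TIPSOTf, −78 → 0 °C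
Reagents that add atoms: dibromomethane, BrCBr; triisopropylsilyl trifluoromethanesulfonate, CC(C)[Si](OS(=O)(=O)C(F)(F)F)(C(C)C)C(C)C
Why: Kowalski ester homologation: LiCHBr2 adds to the ester, the dibromoketone is enolised, bromine–lithium exchange and 1,2-shift of the carbenoid give the ynolate, and the bulky silyl triflate traps it on oxygen.

Step 5
Reactants: 6 3-(methoxymethoxy)-2-methylcyclobut-2-en-1-one; 10 triisopropyl[(5-methylhex-4-en-1-yn-1-yl)oxy]silane
Product: 15 5-(methoxymethoxy)-4-methyl-2-(3-methylbut-2-en-1-yl)-3-[(triisopropylsilyl)oxy]phenol, via vinylketene 11 (not isolated), via vinylcyclobutenone 12 (not isolated), via dienylketene 13 (not isolated), via cyclohexadienone 14 (not isolated)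
Conditions: 10 (1.3 equiv), PhMe, 80 °C then 110 °C, sealed tube
Reagents that add atoms: none
Why: Heating opens 6 by 4π electrocyclic ring opening to vinylketene 11, whose ketene C=C adds [2+2] to the electron-rich alkyne of 10 to give the 4-vinylcyclobutenone 12; a second 4π opening gives dienylketene 13, 6π electrocyclisation gives cyclohexadienone 14, and tautomerisation gives phenol 15. The closest known reaction is the Danheiser benzannulation of cyclobutenones with siloxyalkynes, here run with an alkoxy group on C3 of the cyclobutenone. Ring A closes by 6π electrocyclisation (C4a–C8a) after the [2+2] step has made C8–C8a and C6–C7, and irreversible aromatisation drives the reversible ring openings forward. No stereocentre results, since the quaternary centre of 12 is lost on ring opening. The only selectivity needed is the regiochemistry of the [2+2] step, secured by polarity: the electrophilic ketene carbonyl carbon bonds to the nucleophilic, prenyl-bearing carbon of the ynol ether. C8a therefore carries the free hydroxyl, C8 the prenyl group, C7 the silyl ether, C6 the methyl group, C5 the MOM ether and C4a the only ring hydrogen.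

Step 6
Reactants: 15 5-(methoxymethoxy)-4-methyl-2-(3-methylbut-2-en-1-yl)-3-[(triisopropylsilyl)oxy]phenol
Product: 16 2-hydroxy-6-(methoxymethoxy)-5-methyl-3-(3-methylbut-2-en-1-yl)-4-[(triisopropylsilyl)oxy]benzaldehyde
Conditions: MgCl2, Et3N, (CH2O)n, THF, reflux
Reagents that add atoms: paraformaldehyde (as formaldehyde), C=O
Why: Casnati–Skattebøl ortho-formylation: the magnesium phenoxide delivers formaldehyde to the only free ring position, ortho to the hydroxyl, and a second formaldehyde oxidises the benzylic alkoxide by hydride transfer.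

Step 7
Reactants: 16 2-hydroxy-6-(methoxymethoxy)-5-methyl-3-(3-methylbut-2-en-1-yl)-4-[(triisopropylsilyl)oxy]benzaldehyde
Product: 17 1-[2-hydroxy-6-(methoxymethoxy)-5-methyl-3-(3-methylbut-2-en-1-yl)-4-[(triisopropylsilyl)oxy]phenyl]ethan-1-ol (racemic)
Conditions: MeMgBr (3 equiv), THF, −20 → 0 °C; NH4Cl aq
Reagents that add atoms: methylmagnesium bromide, C[Mg]Br
Why: Grignard addition to the aldehyde after deprotonation of the phenol; the carbinol centre forms as a racemate and is removed in the next step.

Step 8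
Reactants: 17 1-[2-hydroxy-6-(methoxymethoxy)-5-methyl-3-(3-methylbut-2-en-1-yl)-4-[(triisopropylsilyl)oxy]phenyl]ethan-1-ol
Product: 18 1-[2-hydroxy-6-(methoxymethoxy)-5-methyl-3-(3-methylbut-2-en-1-yl)-4-[(triisopropylsilyl)oxy]phenyl]ethan-1-one
Conditions: activated MnO2, CH2Cl2, rt
Reagents that add atoms: none
Why: Selective benzylic alcohol oxidation with MnO2, which should leave the fully substituted phenol, the prenyl alkene and the acetal untouched.

Step 9
Reactants: 18 1-[2-hydroxy-6-(methoxymethoxy)-5-methyl-3-(3-methylbut-2-en-1-yl)-4-[(triisopropylsilyl)oxy]phenyl]ethan-1-one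
Product: 20 5-(methoxymethoxy)-6-methyl-8-(3-methylbut-2-en-1-yl)-7-[(triisopropylsilyl)oxy]-4H-chromen-4-one, via enaminone 19 (not isolated)
Conditions: Me2NCH(OMe)2, PhMe, 90 °C; then AcOH, CH2Cl2, 40 °C
Reagents that add atoms: N,N-dimethylformamide dimethyl acetal, COC(OC)N(C)C
Why: Enaminone formation from the methyl ketone, then addition–elimination by the ortho hydroxyl with loss of dimethylamine, is the standard route to 2-unsubstituted chromones; only the free O8a can close, which fixes the prenyl group at C8.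

Step 10
Reactants: 20 5-(methoxymethoxy)-6-methyl-8-(3-methylbut-2-en-1-yl)-7-[(triisopropylsilyl)oxy]-4H-chromen-4-one; 21 [4-(methoxymethoxy)phenyl]boronic acid
Product: 22 (2S)-5-(methoxymethoxy)-2-[4-(methoxymethoxy)phenyl]-6-methyl-8-(3-methylbut-2-en-1-yl)-7-[(triisopropylsilyl)oxy]chroman-4-one
Conditions: 21 (2 equiv), Pd(OCOCF3)2 (5 mol %), (R)-4-tert-butyl-2-(pyridin-2-yl)-4,5-dihydrooxazole (6 mol %), NH4PF6 (30 mol %), H2O (5 equiv), ClCH2CH2Cl, 60 °C
Reagents that add atoms: none
Why: Palladium-catalysed asymmetric conjugate addition of an arylboronic acid to a chromone (transmetalation to the cationic divalent palladium complex, enantio-determining insertion of C2=C3, protonolysis of the enolate); the tert-butyl group of the (R)-ligand blocks one face so that the aryl group should enter on the face that gives 2S.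

Step 11
Reactants: 22 (2S)-5-(methoxymethoxy)-2-[4-(methoxymethoxy)phenyl]-6-methyl-8-(3-methylbut-2-en-1-yl)-7-[(triisopropylsilyl)oxy]chroman-4-one
Product: 23 (2S)-5-hydroxy-2-(4-hydroxyphenyl)-6-methyl-8-(3-methylbut-2-en-1-yl)-7-[(triisopropylsilyl)oxy]chroman-4-one
Conditions: 3 M HCl aq/MeOH (1:9), 40 °C
Reagents that add atoms: none
Why: Acid-catalysed acetal exchange with methanol removes both MOM ethers, while the silyl ether still on O7 keeps the prenyl group from cyclising onto a neighbouring phenol and C2 is not epimerisable under mild acid.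

Step 12
Reactants: 23 (2S)-5-hydroxy-2-(4-hydroxyphenyl)-6-methyl-8-(3-methylbut-2-en-1-yl)-7-[(triisopropylsilyl)oxy]chroman-4-one
Product: 24 6-methyl-8-prenylnaringenin, (2S)-5,7-dihydroxy-2-(4-hydroxyphenyl)-6-methyl-8-(3-methylbut-2-en-1-yl)chroman-4-one
Conditions: n-Bu4NF, AcOH (1:1), THF, 0 °C
Reagents that add atoms: none
Why: Fluoride cleavage of the aryl silyl ether, buffered with acetic acid so that no free phenoxide or enolate can trigger the retro-oxa-Michael opening of ring C that racemises flavanones.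

**Compound list**

1 | 1-ethoxyprop-1-yne | CCOC#CC | starting material
2 | acetyl chloride | CC(=O)Cl | starting material
3 | ketene | C=C=O | intermediate (not isolated)
4 | 3-ethoxy-2-methylcyclobut-2-en-1-one | CCOC1=C(C)C(=O)C1 | intermediate
5 | 3-hydroxy-2-methylcyclobut-2-en-1-one | CC1=C(O)CC1=O | intermediate
6 | 3-(methoxymethoxy)-2-methylcyclobut-2-en-1-one | COCOC1=C(C)C(=O)C1 | intermediate
7 | ethyl 4-methylpent-3-enoate | CCOC(=O)CC=C(C)C | starting material
8 | lithium 1,1-dibromo-5-methylhexa-1,4-dien-2-olate | [Li]OC(CC=C(C)C)=C(Br)Br | intermediate (not isolated)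
9 | lithium 5-methylhex-4-en-1-yn-1-olate | [Li]OC#CCC=C(C)C | intermediate (not isolated)
10 | triisopropyl[(5-methylhex-4-en-1-yn-1-yl)oxy]silane | CC(C)=CCC#CO[Si](C(C)C)(C(C)C)C(C)C | intermediate
11 | 3-(methoxymethoxy)-2-methylbuta-1,3-dien-1-one | C=C(OCOC)C(C)=C=O | intermediate (not isolated)
12 | 4-[1-(methoxymethoxy)ethenyl]-4-methyl-2-(3-methylbut-2-en-1-yl)-3-[(triisopropylsilyl)oxy]cyclobut-2-en-1-one (racemic) | O=C1C(CC=C(C)C)=C(O[Si](C(C)C)(C(C)C)C(C)C)C1(C)C(=C)OCOC | intermediate (not isolated)
13 | (3E)-5-(methoxymethoxy)-4-methyl-2-(3-methylbut-2-en-1-yl)-3-[(triisopropylsilyl)oxy]hexa-1,3,5-trien-1-one | O=C=C(CC=C(C)C)/C(O[Si](C(C)C)(C(C)C)C(C)C)=C(C)\C(=C)OCOC | intermediate (not isolated)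
14 | 5-(methoxymethoxy)-4-methyl-2-(3-methylbut-2-en-1-yl)-3-[(triisopropylsilyl)oxy]cyclohexa-2,4-dien-1-one | O=C1CC(OCOC)=C(C)C(O[Si](C(C)C)(C(C)C)C(C)C)=C1CC=C(C)C | intermediate (not isolated)
15 | 5-(methoxymethoxy)-4-methyl-2-(3-methylbut-2-en-1-yl)-3-[(triisopropylsilyl)oxy]phenol | CC(C)=CCc1c(O)cc(OCOC)c(C)c1O[Si](C(C)C)(C(C)C)C(C)C | intermediate
16 | 2-hydroxy-6-(methoxymethoxy)-5-methyl-3-(3-methylbut-2-en-1-yl)-4-[(triisopropylsilyl)oxy]benzaldehyde | CC(C)=CCc1c(O)c(C=O)c(OCOC)c(C)c1O[Si](C(C)C)(C(C)C)C(C)C | intermediate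
17 | 1-[2-hydroxy-6-(methoxymethoxy)-5-methyl-3-(3-methylbut-2-en-1-yl)-4-[(triisopropylsilyl)oxy]phenyl]ethan-1-ol (racemic) | CC(C)=CCc1c(O)c(C(C)O)c(OCOC)c(C)c1O[Si](C(C)C)(C(C)C)C(C)C | intermediate
18 | 1-[2-hydroxy-6-(methoxymethoxy)-5-methyl-3-(3-methylbut-2-en-1-yl)-4-[(triisopropylsilyl)oxy]phenyl]ethan-1-one | CC(C)=CCc1c(O)c(C(C)=O)c(OCOC)c(C)c1O[Si](C(C)C)(C(C)C)C(C)C | intermediate
19 | (2E)-3-(dimethylamino)-1-[2-hydroxy-6-(methoxymethoxy)-5-methyl-3-(3-methylbut-2-en-1-yl)-4-[(triisopropylsilyl)oxy]phenyl]prop-2-en-1-one | CC(C)=CCc1c(O)c(C(=O)/C=C/N(C)C)c(OCOC)c(C)c1O[Si](C(C)C)(C(C)C)C(C)C | intermediate (not isolated)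
20 | 5-(methoxymethoxy)-6-methyl-8-(3-methylbut-2-en-1-yl)-7-[(triisopropylsilyl)oxy]-4H-chromen-4-one | CC(C)=CCc1c(O[Si](C(C)C)(C(C)C)C(C)C)c(C)c(OCOC)c2c1OC=CC2=O | intermediate
21 | [4-(methoxymethoxy)phenyl]boronic acid | COCOc1ccc(B(O)O)cc1 | starting material
22 | (2S)-5-(methoxymethoxy)-2-[4-(methoxymethoxy)phenyl]-6-methyl-8-(3-methylbut-2-en-1-yl)-7-[(triisopropylsilyl)oxy]chroman-4-one | CC(C)=CCc1c(O[Si](C(C)C)(C(C)C)C(C)C)c(C)c(OCOC)c2c1O[C@H](c1ccc(OCOC)cc1)CC2=O | intermediate
23 | (2S)-5-hydroxy-2-(4-hydroxyphenyl)-6-methyl-8-(3-methylbut-2-en-1-yl)-7-[(triisopropylsilyl)oxy]chroman-4-one | CC(C)=CCc1c(O[Si](C(C)C)(C(C)C)C(C)C)c(C)c(O)c2c1O[C@H](c1ccc(O)cc1)CC2=O | intermediate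
24 | 6-methyl-8-prenylnaringenin, (2S)-5,7-dihydroxy-2-(4-hydroxyphenyl)-6-methyl-8-(3-methylbut-2-en-1-yl)chroman-4-one | CC(C)=CCc1c(O)c(C)c(O)c2c1O[C@H](c1ccc(O)cc1)CC2=O | target

**Step count**

Total: 12 steps. Longest linear sequence: 11 steps (steps 1–3, then 5–12); the siloxyalkyne branch (step 4) joins at step 5.

**Steps most likely to fail**

1. Step 5. The donor-stabilised cyclobutenone may open too slowly, so that decomposition of the acetal or thermal silyl migration in the ynol ether overtakes the cycloaddition.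
Fallback: it sets out from siloxyalkyne 10 and returns at vinylketene 11, hence through 12 to phenol 15. Commercial ethyl 2-methylacetoacetate is O-alkylated (NaH, MOMCl, THF/DMPU) to ethyl (2E)-3-(methoxymethoxy)-2-methylbut-2-enoate F1. Saponification (KOH, EtOH/H2O) gives potassium (2E)-3-(methoxymethoxy)-2-methylbut-2-enoate F2, and (COCl)2 in CH2Cl2 gives (2E)-3-(methoxymethoxy)-2-methylbut-2-enoyl chloride F3. Slow addition of the acid chloride to 10 and Et3N at room temperature should generate 11 by 1,4-dehydrochlorination, with no electrocyclic opening needed. The known ketene–siloxyalkyne [2+2] then gives 12, and warming to 80 °C completes the rearrangement to 15.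

2. Step 10. Insertion into an electron-rich, peri-substituted chromone may be slow, so that protodeboronation of the boronic acid wins, or facial discrimination may be insufficient.
Fallback: it sets out from acetophenone 18 and returns at 22. Pyrrolidine-mediated condensation of 18 with commercial 4-(methoxymethoxy)benzaldehyde (EtOH, 60 °C; aldol condensation then oxa-Michael closure, Kabbe type) should give racemic 5-(methoxymethoxy)-2-[4-(methoxymethoxy)phenyl]-6-methyl-8-(3-methylbut-2-en-1-yl)-7-[(triisopropylsilyl)oxy]chroman-4-one F4. Kinetic resolution by Noyori-type asymmetric transfer hydrogenation ([RuCl(p-cymene)((R,R)-TsDPEN)], HCO2H/Et3N, rt, stopped near half conversion) is expected to reduce the 2R enantiomer to (2R,4R)-5-(methoxymethoxy)-2-[4-(methoxymethoxy)phenyl]-6-methyl-8-(3-methylbut-2-en-1-yl)-7-[(triisopropylsilyl)oxy]chroman-4-ol F5. The unreacted ketone, separated by chromatography, is 22.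

3. Step 4. The amide base or LiCHBr2 may deprotonate the doubly activated allylic α-CH2 of the ester instead of adding to the carbonyl, with conjugation of the alkene.
Fallback: it sets out from ester 7 and returns at lithium ynolate 9. Reduction with i-Bu2AlH (CH2Cl2, −78 °C) gives 4-methylpent-3-enal F6. Corey–Fuchs olefination (CBr4, PPh3, CH2Cl2, 0 °C) gives 1,1-dibromo-5-methylhexa-1,4-diene F7, and n-BuLi (2 equiv, THF, −78 °C) gives lithium 5-methylhex-4-en-1-yn-1-ide F8. Oxidation of this acetylide in the same flask with LiOOt-Bu (from t-BuOOH and LiN(SiMe3)2, −78 → 0 °C) gives 9, which is silylated with TIPSOTf as in step 4.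

**Further compounds**

F1 | step 5 | ethyl (2E)-3-(methoxymethoxy)-2-methylbut-2-enoate | CCOC(=O)/C(C)=C(C)/OCOC
F2 | step 5 | potassium (2E)-3-(methoxymethoxy)-2-methylbut-2-enoate | [K+].[O-]C(=O)/C(C)=C(C)/OCOC
F3 | step 5 | (2E)-3-(methoxymethoxy)-2-methylbut-2-enoyl chloride | ClC(=O)/C(C)=C(C)/OCOC
F4 | step 10 | racemic 5-(methoxymethoxy)-2-[4-(methoxymethoxy)phenyl]-6-methyl-8-(3-methylbut-2-en-1-yl)-7-[(triisopropylsilyl)oxy]chroman-4-one | CC(C)=CCc1c(O[Si](C(C)C)(C(C)C)C(C)C)c(C)c(OCOC)c2c1OC(c1ccc(OCOC)cc1)CC2=O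
F5 | step 10 | (2R,4R)-5-(methoxymethoxy)-2-[4-(methoxymethoxy)phenyl]-6-methyl-8-(3-methylbut-2-en-1-yl)-7-[(triisopropylsilyl)oxy]chroman-4-ol | CC(C)=CCc1c(O[Si](C(C)C)(C(C)C)C(C)C)c(C)c(OCOC)c2c1O[C@@H](c1ccc(OCOC)cc1)C[C@H]2O
F6 | step 4 | 4-methylpent-3-enal | CC(C)=CCC=O
F7 | step 4 | 1,1-dibromo-5-methylhexa-1,4-diene | CC(C)=CCC=C(Br)Br
F8 | step 4 | lithium 5-methylhex-4-en-1-yn-1-ide | [Li]C#CCC=C(C)C
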